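**Plan**

- Retrosynthesis: after removal of the benzyl and 5-ethyl ethers, each ring C is opened at O1–C2, C2–C3 and C4–C4a (flavone, chalcone, acetophenone). Each ring A is then cut at C8a–C8, C6–C7 and C4a–C8a, leaving 1,4-dimethoxybuta-1,3-diyne and two molecules of 3-ethoxycyclobut-2-en-1-one.
- Enabling feature: every ring A has oxygen on C5, C7 and C8a and carbon on C8. This is the pattern written by an alkoxyalkyne (C7, C8) and a 3-alkoxy vinylketene (C8a, C6, C5, C4a), so the C8–C8'' bond can already exist as the central bond of a dialkoxydiyne.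
- Forward: two molecules of methoxyacetylene are joined (axis first) and both rings A are closed around the diyne in one operation. Both rings C follow by C-acetylation, Claisen–Schmidt condensation (rings B arrive with 4-(benzyloxy)benzaldehyde) and oxidative cyclisation; BCl3 then frees the 5- and 4'-hydroxyls.
- Stereochemistry: the target has no stereocentre. The 8,8'' axis arises without control as a racemate, and the E geometry of the chalcone is thermodynamic and vanishes in the flavone.

Key step: step 3

Assumption: the target is taken as drawn, with no assigned sense of the 8,8'' axis, so the racemic biflavone is the goal. Diyne 4 is handled only as a cold solution and used at once.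

**Route**

Step 1
Reactants: 1 chloroacetaldehyde dimethyl acetal
Product: 3 methoxyethyne (methoxyacetylene), via sodium methoxyethynide 2 (not isolated)
Conditions: NaNH2 (3.2 equiv), liq. NH3, −33 °C; then cold sat. aq. NaCl, −20 °C; distilled at low temperature into cold acetone
Reagents that add atoms: none
Why: NaNH2-mediated elimination of methanol and then of HCl from an α-chloro acetal, with the third equivalent of base holding the product as its acetylide, is the standard preparation of alkoxyacetylenes, and protonation of 2 should release the volatile ynol ether.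

Step 2
Reactants: 3 methoxyethyne (2 equiv)
Product: 4 1,4-dimethoxybuta-1,3-diyne
Conditions: CuCl (10 mol %), TMEDA (20 mol %), O2 (1 atm, closed; 0.5 equiv consumed), acetone, −10 → 0 °C; cold NH3/NH4Cl buffer wash, exchange into toluene at ≤ 0 °C
Reagents that add atoms: none
Why: Glaser–Hay oxidative homocoupling joins two molecules of the terminal alkyne 3 at their acetylenic carbons, the two acetylenic hydrogens leaving as water, under amine-buffered, non-acidic conditions that an ynol ether should tolerate; the future C8–C8'' bond is made here as the central sp–sp bond.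

Step 3
Reactants: 4 1,4-dimethoxybuta-1,3-diyne; 5 3-ethoxycyclobut-2-en-1-one (3 equiv)
Product: 8 4,4'-diethoxy-6,6'-dimethoxybiphenyl-2,2'-diol, via 3-ethoxybuta-1,3-dien-1-one 6 (not isolated), via 5-ethoxy-3-methoxy-2-(methoxyethynyl)phenol 7 (not isolated)
Conditions: toluene (0.05 M in 4), Ar, sealed vessel, 80 °C then 110 °C; then K2CO3, MeOH, rt
Reagents that add atoms: none
Why: Proposed new method: heating opens 5 by 4-electron electrocyclic ring opening to vinylketene 6, whose ketene carbon is attacked by the nucleophilic inner carbon of one ynol ether of 4 in a (2+2) cycloaddition, the resulting 4-vinylcyclobutenone opens to a dienylketene, and 6-electron electrocyclisation followed by tautomerisation gives phenol 7, which repeats the cascade at its remaining aryl ynol ether to give 8. The closest known reaction is the Danheiser benzannulation of cyclobutenones with alkoxy- and siloxyalkynes, which has not been run twice on a 1,4-dialkoxybutadiyne. Each ring A is closed by the 6-electron electrocyclisation that forms C4a–C8a, after the (2+2) addition and ring opening have set C8a–C8 and C6–C7 around the C8–C8'' bond that was already in place. No stereocentre is formed and the tetra-ortho-substituted axis arises as a racemate. The step needs a single orientation in each ketene–alkyne union, and the methoxy group secures it by making the inner alkyne carbon the nucleophile, so that the methoxyl ends on C7 beside the axis, the ketene oxygen on C8a and the ethoxyl of 5 on C5. The excess of 5 is meant to let the second, more hindered annulation outrun side reactions of 7, and the methanolysis returns any phenol that was acylated by surplus ketene.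

Step 4
Reactants: 8 4,4'-diethoxy-6,6'-dimethoxybiphenyl-2,2'-diol
Product: 10 1,1'-(4,4'-diethoxy-2,2'-dihydroxy-6,6'-dimethoxybiphenyl-3,3'-diyl)diethanone, via 4,4'-diethoxy-6,6'-dimethoxybiphenyl-2,2'-diyl diacetate 9 (not isolated)
Conditions: Ac2O, BF3·OEt2, AcOH, 0 → 85 °C; then MeOH/H2O, reflux
Reagents that add atoms: acetic anhydride, CC(=O)OC(C)=O
Why: O-acetylation followed by BF3-promoted Fries rearrangement (Friedel–Crafts acylation) should place each acetyl group on C4a, the only free position ortho to the phenol, because the product is held there as a difluoroboron chelate that the aqueous methanol hydrolyses.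

Step 5
Reactants: 10 1,1'-(4,4'-diethoxy-2,2'-dihydroxy-6,6'-dimethoxybiphenyl-3,3'-diyl)diethanone; 11 4-(benzyloxy)benzaldehyde (2.5 equiv)
Product: 12 (2E,2'E)-1,1'-(4,4'-diethoxy-2,2'-dihydroxy-6,6'-dimethoxybiphenyl-3,3'-diyl)bis{3-[4-(benzyloxy)phenyl]prop-2-en-1-one}
Conditions: KOH, EtOH/THF, 0 °C → rt
Reagents that add atoms: none
Why: Twofold Claisen–Schmidt aldol condensation with a non-enolisable aldehyde; dehydration of the aldolate under equilibrating basic conditions should give the E enones.

Step 6
Reactants: 12 (2E,2'E)-1,1'-(4,4'-diethoxy-2,2'-dihydroxy-6,6'-dimethoxybiphenyl-3,3'-diyl)bis{3-[4-(benzyloxy)phenyl]prop-2-en-1-one}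
Product: 14 4',4'''-bis(benzyloxy)-5,5''-diethoxy-7,7''-dimethoxy-8,8''-biflavone, via bis(flavanone) 13 (not isolated)
Conditions: I2 (20 mol %), DMSO, 130 °C
Reagents that add atoms: none
Why: Iodine-catalysed oxidative cyclisation of 2'-hydroxychalcones, in which 6-endo oxa-Michael closure of each C8a phenol gives flavanone 13, α-iodination and loss of HI give the flavone, and DMSO reoxidises HI to I2; the transient C2 stereocentres are erased.

Step 7
Reactants: 14 4',4'''-bis(benzyloxy)-5,5''-diethoxy-7,7''-dimethoxy-8,8''-biflavone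
Product: 15 5,5'',4',4'''-tetrahydroxy-7,7''-dimethoxy-8,8''-biflavone (target)
Conditions: BCl3 (1 M in CH2Cl2, excess), C6HMe5, CH2Cl2, −78 °C → rt; then MeOH, aq. NaHCO3
Reagents that add atoms: none
Why: Lewis-acid ether cleavage with BCl3, in which the benzyl ethers fall at low temperature with pentamethylbenzene as cation trap and the 5-ethyl ethers are cleaved through the six-membered boron chelate with the C4 carbonyl, while the unchelated 7-methyl ethers should not be attacked.

**Compound list**

1 | chloroacetaldehyde dimethyl acetal (2-chloro-1,1-dimethoxyethane) | COC(CCl)OC | starting material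
2 | sodium methoxyethynide (not isolated) | [Na+].[C-]#COC | intermediate
3 | methoxyethyne | COC#C | intermediate
4 | 1,4-dimethoxybuta-1,3-diyne | COC#CC#COC | intermediate
5 | 3-ethoxycyclobut-2-en-1-one | CCOC1=CC(=O)C1 | starting material
6 | 3-ethoxybuta-1,3-dien-1-one, the vinylketene (not isolated) | CCOC(=C)C=C=O | intermediate
7 | 5-ethoxy-3-methoxy-2-(methoxyethynyl)phenol (not isolated) | CCOc1cc(O)c(C#COC)c(OC)c1 | intermediate
8 | 4,4'-diethoxy-6,6'-dimethoxybiphenyl-2,2'-diol (racemic axis) | CCOc1cc(O)c(-c2c(O)cc(OCC)cc2OC)c(OC)c1 | intermediate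
9 | 4,4'-diethoxy-6,6'-dimethoxybiphenyl-2,2'-diyl diacetate (not isolated) | CCOc1cc(OC(C)=O)c(-c2c(OC(C)=O)cc(OCC)cc2OC)c(OC)c1 | intermediate
10 | 1,1'-(4,4'-diethoxy-2,2'-dihydroxy-6,6'-dimethoxybiphenyl-3,3'-diyl)diethanone | CC(=O)c1c(OCC)cc(OC)c(-c2c(OC)cc(OCC)c(C(C)=O)c2O)c1O | intermediate
11 | 4-(benzyloxy)benzaldehyde | O=Cc1ccc(OCc2ccccc2)cc1 | starting material
12 | (2E,2'E)-bis(chalcone): each acetyl of 10 condensed with 11 to an E 3-[4-(benzyloxy)phenyl]prop-2-enoyl group | O=C(/C=C/c1ccc(OCc2ccccc2)cc1)c1c(OCC)cc(OC)c(-c2c(OC)cc(OCC)c(C(=O)/C=C/c3ccc(OCc4ccccc4)cc3)c2O)c1O | intermediate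
13 | 4',4'''-bis(benzyloxy)-5,5''-diethoxy-7,7''-dimethoxy-8,8''-biflavanone (not isolated; C2 and C2'' unassigned, mixture of diastereomers) | CCOc1cc(OC)c(-c2c(OC)cc(OCC)c3c2OC(c2ccc(OCc4ccccc4)cc2)CC3=O)c2c1C(=O)CC(c1ccc(OCc3ccccc3)cc1)O2 | intermediate
14 | 4',4'''-bis(benzyloxy)-5,5''-diethoxy-7,7''-dimethoxy-8,8''-biflavone | CCOc1cc(OC)c(-c2c(OC)cc(OCC)c3c(=O)cc(-c4ccc(OCc5ccccc5)cc4)oc23)c2oc(-c3ccc(OCc4ccccc4)cc3)cc(=O)c12 | intermediate
15 | 5,5'',4',4'''-tetrahydroxy-7,7''-dimethoxy-8,8''-biflavone (CNP0151059.0, racemic axis) | COc1cc(O)c2c(=O)cc(-c3ccc(O)cc3)oc2c1-c1c(OC)cc(O)c2c(=O)cc(-c3ccc(O)cc3)oc12 | target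

**Count**

Total steps: 7. Longest linear sequence: 7 (steps 1 to 7 from compound 1; compounds 5 and 11 are purchased).

**Steps most likely to fail**

1. Step 3. The diyne may oligomerise on heating, the cascade may stall after one annulation because the hindered aryl ynol ether of 7 reacts slowly, or the new phenol of 7 may add to its own ynol ether before the second ketene arrives. The fallback uses known chemistry and makes the 8,8'' bond by Ullmann coupling of two finished flavone halves; it sets out from aldehyde 11 and comes back to the route at target 15. Commercial 1-(2-hydroxy-4,6-dimethoxyphenyl)ethanone would be iodinated ortho to the chelated hydroxyl (benzyltrimethylammonium dichloroiodate, NaHCO3, CH2Cl2/MeOH) to 1-(2-hydroxy-3-iodo-4,6-dimethoxyphenyl)ethanone F1. Claisen–Schmidt condensation with 11 (KOH, EtOH) should give the E chalcone (2E)-3-[4-(benzyloxy)phenyl]-1-(2-hydroxy-3-iodo-4,6-dimethoxyphenyl)prop-2-en-1-one F2. I2 in DMSO should close it to 4'-(benzyloxy)-8-iodo-5,7-dimethoxyflavone F3. Ullmann homocoupling of two molecules of F3 (activated Cu powder, DMF, 150 °C) should give 4',4'''-bis(benzyloxy)-5,5'',7,7''-tetramethoxy-8,8''-biflavone F4. BCl3 with pentamethylbenzene, as in step 7, should then cleave the benzyl ethers and the chelated 5-methyl ethers and deliver 15.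

2. Step 2. The volatile alkyne may be lost, and the ynol ether or the diyne may hydrate or oligomerise during the aerobic coupling and its work-up. The fallback replaces the free alkyne by a storable silane; it sets out from acetylide 2 and comes back at diyne 4. After removal of ammonia, 2 would be suspended in THF and silylated with Me3SiCl to (methoxyethynyl)trimethylsilane F5, which can be distilled and kept. Desilylative oxidative homocoupling of two molecules of the alkynylsilane (CuCl, DMF, air, rt → 40 °C), which runs through the alkynylcopper, should give 4 without handling methoxyethyne.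

3. Step 4. Acylation may go para to the phenol (C6) as well as ortho (C4a), and the acid may dehydrate the 2,2'-biphenol to a dibenzofuran before it is acetylated. The fallback builds ring C from the phenol oxygen through a tether, so that C4a is the only position the acyl carbon can reach; it sets out from biphenol 8 and comes back at biflavone 14, replacing steps 4 to 6. 1-(Benzyloxy)-4-ethynylbenzene would be converted (n-BuLi, then ClCO2Me, THF, −78 °C) to methyl 3-[4-(benzyloxy)phenyl]prop-2-ynoate F6. Twofold oxa-Michael addition of 8 (Cs2CO3, DMF, 60 °C) should give the bis(β-aryloxycinnamate) dimethyl ester F7, mainly as the Z,Z isomer from anti addition. Saponification (LiOH, THF/H2O) should give the diacid F8. Friedel–Crafts closure through the mixed anhydride (trifluoroacetic anhydride, CH2Cl2, 0 °C → rt), conditions that leave benzyl ethers intact, should give 14.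

**Further compounds**

F1 | step 3 | 1-(2-hydroxy-3-iodo-4,6-dimethoxyphenyl)ethanone | CC(=O)c1c(O)c(I)c(OC)cc1OC
F2 | step 3 | (2E)-3-[4-(benzyloxy)phenyl]-1-(2-hydroxy-3-iodo-4,6-dimethoxyphenyl)prop-2-en-1-one | O=C(/C=C/c1ccc(OCc2ccccc2)cc1)c1c(O)c(I)c(OC)cc1OC
F3 | step 3 | 4'-(benzyloxy)-8-iodo-5,7-dimethoxyflavone | COc1cc(OC)c2c(=O)cc(-c3ccc(OCc4ccccc4)cc3)oc2c1I
F4 | step 3 | 4',4'''-bis(benzyloxy)-5,5'',7,7''-tetramethoxy-8,8''-biflavone | COc1cc(OC)c2c(=O)cc(-c3ccc(OCc4ccccc4)cc3)oc2c1-c1c(OC)cc(OC)c2c(=O)cc(-c3ccc(OCc4ccccc4)cc3)oc12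
F5 | step 2 | (methoxyethynyl)trimethylsilane | COC#C[Si](C)(C)C
F6 | step 4 | methyl 3-[4-(benzyloxy)phenyl]prop-2-ynoate | COC(=O)C#Cc1ccc(OCc2ccccc2)cc1
F7 | step 4 | dimethyl (2Z,2'Z)-3,3'-[(4,4'-diethoxy-6,6'-dimethoxybiphenyl-2,2'-diyl)bis(oxy)]bis{3-[4-(benzyloxy)phenyl]prop-2-enoate} | COC(=O)/C=C(\Oc1cc(OCC)cc(OC)c1-c1c(OC)cc(OCC)cc1O/C(=C\C(=O)OC)c1ccc(OCc2ccccc2)cc1)c1ccc(OCc2ccccc2)cc1
F8 | step 4 | (2Z,2'Z)-3,3'-[(4,4'-diethoxy-6,6'-dimethoxybiphenyl-2,2'-diyl)bis(oxy)]bis{3-[4-(benzyloxy)phenyl]prop-2-enoic acid} | OC(=O)/C=C(\Oc1cc(OCC)cc(OC)c1-c1c(OC)cc(OCC)cc1O/C(=C\C(O)=O)c1ccc(OCc2ccccc2)cc1)c1ccc(OCc2ccccc2)cc1
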